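The reaction phase is charged without reagent, so at the first instant product cannot form, while substrate already pairs away at 0.0620 mM/s.

    reagent in the reaction phase + protic impurity → quenched reagent (k1 = 2400 /M/s)
    substrate + reagent in the reaction phase → product (k2 = 370 /M/s)
    2 substrate → homo dimer (k3 = 31 /M/s)
    reagent in the reaction phase ⇌ reagent in the second phase, rate k4*([reagent in the reaction phase] - [reagent in the second phase]/K4) per volume of the first phase (K4 = 0.74, k4 = 0.088 /s)
    crystals ⇌ product, rate k5*(cs5 - [product]) while solid is left; crystals form when [product] > cs5 (cs5 = 0.090 mM, k5 = 30 /s)

substrate 0.0010 M; reagent in the second phase 1.20 mM; protic impurity 0.0500 mM; time 30 s; volume of the second phase over the first 1.0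

- percentages count the substrate that a species holds: one homo dimer counts as two
- product is meant together with its crystals
- a step written with two of one species runs at k times the square of its concentration and takes two of it each time
- in the second phase: reagent in the second phase; everything else is in the first
- charges count per volume of the first phase; a concentration in a rate is the amount of a species over the volume of its own phase; every rate counts per litre of the first phase
- solid, in amounts per volume of the solution: crystals
- run time (flask): 30 s

- product and crystals together at 30 s, in percent of the substrate charged
- the change that raises the amount of product and crystals together at 30 s, in percent of the substrate charged most ("none" if none brings more than 2 percentage points) (blue / amber / ochre / violet / none)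
- amount of product and crystals together at 30 s, in percent of the substrate charged, after blue

- blue: doubling the solubility in step 5, all else as stated
- amber: doubling the transfer coefficient of step 4, all else as stated
- ochre: doubling the dissolution coefficient of step 5, all else as stated
- violet: doubling the amount of reagent in the second phase, all else as stated

You asked for a quick number and suspect the early seconds; here is my reckoning. With substrate and reagent in the second phase held at their charges, I reckon [reagent in the reaction phase] climbing with a time constant of 2.18 s, fed at 0.143 mM/s, to a plateau of 0.312 mM. I leave out the protic impurity, whose charge is 4.17% of the reagent's.

On that plateau the product route is pseudo-first-order in substrate, and dividing one substrate loss by the other integrates in closed form. Carry the crossover X = 1.86 mM, the [substrate] at which product and homo dimer take substrate equally fast: the product constant times [reagent in the reaction phase], over 2 times the dimer constant.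

Product made while substrate falls is X ln((X + [substrate] at the start)/(X + [substrate] at the end)). The lag takes [substrate] to 0.865 mM, and I reckon 0.0242 mM at 30 s, so y comes to 68.6%.

Step 5 moves product between solution and crystals, and y counts both, so blue keeps my number. In my reckoning violet doubles X, lifting the yield at full conversion from 71.0% to 77.7%, so I pick violet, though I did not reckon amber.

Your forecast gives 67%, a little below mine, with violet and 67%; its ground for violet is that doubling the reagent “raises both the early feed and the later reagent level”.

| | mine | forecast | simulation |
|---|---|---|---|
| y | 68.6% | 67% | 67.1% |
| best | violet | violet | violet |
| yb | 68.6% | 67% | 67.1% |

Violet adds 14 percentage points, amber 6.2 points, blue 0 points. For the neighbour flask charged with 0.0017 M of substrate, the same reckoning gives X = 1.19 mM and 50.9%; that flask reads 49.3%. The flask itself has not come to rest at 30 s: 3.95% of substrate remains, and the reagent reading of 2.59 × 10⁻⁴ M moves X from 1.86 mM to 1.55 mM, with which I reckon that remainder as 3.90% more product, 71.0% in sum. At 300 s the flask reads 71.0%, with homo dimer at 29.0%.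

The rate constants are invented; the run is a simulation.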